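the same everywhere: capture agent 1.30 mM; time 80 s

| charge | substrate | reagent | remark |
|---|---|---|---|
| south-east | 13 mM | 15.6 mM | everything together at the start |
| south | 13 mM | 15.6 mM (fed, over 50 s) | all else is in the flask from the start; the feed brings no volume worth counting |
| east | 13 mM (in portions, 3, over 50 s) | 15.6 mM | first portion at the start, last at 50 s |
| north | 13 mM (fed, over 50 s) | 15.6 mM | all else is in the flask from the start; the feed brings no volume worth counting |

- the flask with the highest share of target in target plus side product ("all alike" if they lie within 1.5 percentage points) (south-east / south / east / north / all alike)
- share of target in target plus side product at the end, south-east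
- share of target in target plus side product at the end, south
- share of target in target plus side product at the end, east
- share of target in target plus side product at the end, north

    reagent + intermediate A → side product (k1 = 2.18 L mol⁻¹ s⁻¹)
    reagent + intermediate A → target (k2 = 1.34 L mol⁻¹ s⁻¹)
    intermediate A ⇌ intermediate B (K3 = 0.855, k3 = 0.00475 s⁻¹)
    reagent + intermediate B ⇌ intermediate C (K4 = 25 L mol⁻¹, k4 = 9.64 L mol⁻¹ s⁻¹)
    substrate + reagent → intermediate A (k5 = 1.58 L mol⁻¹ s⁻¹)
    capture agent + intermediate A → trapped intermediate (k6 = 0.653 L mol⁻¹ s⁻¹)

The step to side product has the larger constant, 2.18 L mol⁻¹ s⁻¹ against 1.34 L mol⁻¹ s⁻¹ for the step to target, and the meeting opened on what dosing does to that.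

The first speaker argued that the feeds should matter, since the dosing time stands at 1.2 times the lifetime of substrate against everything charged. The second speaker, whose reckoning I adopted as my own, wrote y and u for target and side product as fractions of the substrate charged. She replied that both arrows start from the same pair, reagent and intermediate A, so that y and u grow in the ratio 1.34 L mol⁻¹ s⁻¹ to 2.18 L mol⁻¹ s⁻¹ at each instant. Both begin at zero and the scheme consumes neither. She therefore asked what the end state must be and entered the split, the fraction y/(y+u) of product that is target, the selectivity factor written as a share: 38.1 %.

The first speaker objected that capture agent takes intermediate A away and that intermediates B and C hold it back. The reply was that these steps change how much intermediate A meets reagent, not how that encounter divides. Asked how fast the end state is approached, she said the ratio needs no approach: it stands from the first product onward. The amounts are another matter, but the half-life of substrate by step 5 taken by itself, at the charges of south-east, is 28 s, shorter than the 80 s of the run, so south-east should have product to read. The meeting committed to the split for each flask, and so to a tie.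

The forecast, made separately, gave 38.07 % for south-east, 38.07 % for south, 38.07 % for east and 38.07 % for north, with the verdict all alike. Its ground was that the ratio holds “whatever the concentrations of reagent and A are”.

The simulation gives 38.1 % for south-east, 38.1 % for south, 38.1 % for east and 38.1 % for north, and the verdict all alike.

Take north again, charged with 27 mM of reagent instead of 15.6 mM, time held. The split has no reagent term, so it is carried over unchanged. North itself reads target 11.1 % and side product 18.0 % of the substrate charged at 80.0 s. The neighbour reads side product 33.4 %, and the split turns that into target of 20.6 %. The neighbour's target reads 20.5 %, about twice north's, and its share is 38.1 %.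

The rate constants belong to no real substance; the run is a simulation.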